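**Plan**

- Retrosynthetic cuts, in order: the two aryl silyl ethers; the C7''–H bond (back to a ketone); the ring C–C7'' bond (aryllithium on a Weinreb amide); the O4'–C8'' ether bond (Mitsunobu with ethyl (S)-lactate); the C9 methyl back to a carboxyl; the C7'–H bond back to a C7'–O bond; then C7–C8 (benzylation) and C7'–C8' (crotylation).
- Enabling feature: C7' is a benzylic methylene next to C8', so it can carry for a time an oxygen that joins C7', C8', C8 and C9 (as the carbonyl) into a five-membered γ-lactone ring.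
- Forward order: ring B aldehyde → syn crotylboration → hydroboration → oxidative lactonisation (the only ring formed, a temporary one) → enolate benzylation with the ring A bromide → one hydrogenolysis that opens the ring, turns C7' into CH2 and frees the ring B phenol → carboxyl to C9 methyl → aryl ether → ring C → carbinol → desilylation.
- Stereochemistry: C7' and C8' from the chiral phosphoric acid and the Z-crotyl geometry; C8 from alkylation anti to the lactone substituents; C8'' from ethyl (S)-lactate with Mitsunobu inversion; C7'' from chelation-controlled reduction (erythro).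

Key step: step 6

Remark: locants follow the neolignan numbering of the target name (C7–C9 with ring A, primed with ring B, doubly primed with ring C). The (R)-configured phosphoric acid of step 1 is assumed to direct re-face attack on the aryl aldehyde, as is usual for this catalyst class; the configuration of the first alcohol would be checked before material is carried on. Metal alkoxides and boron esters that only await aqueous work-up (steps 4, 8, 15) are not numbered.

**Route**

Step 1
Reactants: 1 4-benzyloxy-3,5-dimethoxybenzaldehyde; 2 (Z)-crotylboronic acid pinacol ester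
Product: 4 (1R,2S)-1-(4-benzyloxy-3,5-dimethoxyphenyl)-2-methylbut-3-en-1-ol, via homoallyl pinacol borate 3 (not isolated)
Conditions: 2 (1.3 equiv), (R)-3,3'-bis(2,4,6-triisopropylphenyl)-1,1'-binaphthyl-2,2'-diyl hydrogen phosphate (5 mol %), toluene, −30 °C; then aq NaHCO3
Reagents that add atoms: none
Why: Brønsted-acid-catalysed asymmetric crotylboration through a closed chair (Zimmerman–Traxler) transition state, in which the Z-crotyl geometry gives the syn relation and the chiral phosphoric acid, hydrogen-bonded to a boronate oxygen, selects the re face of the aldehyde and so fixes C7' (R) and C8'.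

Step 2
Reactants: 4 (1R,2S)-1-(4-benzyloxy-3,5-dimethoxyphenyl)-2-methylbut-3-en-1-ol
Product: 6 (1R,2S)-1-(4-benzyloxy-3,5-dimethoxyphenyl)-2-methylbutane-1,4-diol, via B-alkyl-9-borabicyclononane 5 (not isolated)
Conditions: 9-borabicyclo[3.3.1]nonane (0.5 M in THF, 2.5 equiv), THF, 0 °C to rt; then NaOH, H2O2, H2O, 0 °C to rt
Reagents that add atoms: hydrogen peroxide, OO
Why: Anti-Markovnikov hydroboration–oxidation, in which the bulky dialkylborane places boron on the terminal carbon only and no stereocentre is touched.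

Step 3
Reactants: 6 (1R,2S)-1-(4-benzyloxy-3,5-dimethoxyphenyl)-2-methylbutane-1,4-diol
Product: 9 (4S,5R)-5-(4-benzyloxy-3,5-dimethoxyphenyl)-4-methyldihydrofuran-2(3H)-one, via hydroxy aldehyde 7 (not isolated), via lactol 8 (not isolated)
Conditions: 2,2,6,6-tetramethylpiperidin-1-oxyl (0.2 equiv), PhI(OAc)2 (2.5 equiv), CH2Cl2, rt
Reagents that add atoms: none
Why: Nitroxyl-catalysed oxidative lactonisation, in which the oxoammonium species oxidises the primary alcohol in preference to the benzylic one, the aldehyde is trapped as the lactol and oxidised again, so the syn relation of hydroxyl and methyl becomes the 4,5-cis lactone.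

Step 4
Reactants: 10 4-(tert-butyldimethylsilyloxy)-3-methoxybenzaldehyde
Product: 11 [4-(tert-butyldimethylsilyloxy)-3-methoxyphenyl]methanol
Conditions: NaBH4, MeOH–THF, 0 °C
Reagents that add atoms: none
Why: Borohydride reduction of an aryl aldehyde, short and cold enough for the aryl silyl ether to survive.

Step 5
Reactants: 11 [4-(tert-butyldimethylsilyloxy)-3-methoxyphenyl]methanol
Product: 12 [4-(bromomethyl)-2-methoxyphenoxy](tert-butyl)dimethylsilane
Conditions: CBr4, PPh3, CH2Cl2, 0 °C; used at once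
Reagents that add atoms: carbon tetrabromide, BrC(Br)(Br)Br
Why: Appel bromination under neutral conditions, chosen because the electron-rich para-silyloxybenzyl bromide tolerates neither acid nor storage.

Step 6
Reactants: 9 (4S,5R)-5-(4-benzyloxy-3,5-dimethoxyphenyl)-4-methyldihydrofuran-2(3H)-one; 12 [4-(bromomethyl)-2-methoxyphenoxy](tert-butyl)dimethylsilane
Product: 14 (3S,4S,5R)-5-(4-benzyloxy-3,5-dimethoxyphenyl)-3-[4-(tert-butyldimethylsilyloxy)-3-methoxybenzyl]-4-methyldihydrofuran-2(3H)-one, via lithium enolate 13 (not isolated)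
Conditions: LiN(SiMe3)2 (1.05 equiv), THF, −78 °C, 45 min; then 12 (1.2 equiv), DMPU (2 equiv), −78 to −40 °C; aq NH4Cl
Reagents that add atoms: none
Why: LiN(SiMe3)2 removes a proton from the lactone carbon that becomes C8 and gives the planar lithium enolate 13, which displaces bromide from the benzylic carbon of 12 by SN2 and so forms the C7–C8 bond. The closest known reaction type is the trans-selective alpha-alkylation of beta-substituted gamma-butyrolactone enolates used for dibenzylbutyrolactone lignans. No ring closes in this step; the lactone made in step 3 serves only as a template. The new stereocentre C8 is controlled by the ring, because the C8' methyl and the cis C7' aryl cover the same face of the enolate envelope and the electrophile must enter from the other face, which puts the benzyl group trans to the methyl (3S). The step needs mono-alkylation without epimerisation; complete kinetic deprotonation with a hindered amide base before the bromide is added, the low temperature, and the fact that the 3,4-trans product is also the more stable C8 epimer should secure this.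

Step 7
Reactants: 14 (3S,4S,5R)-5-(4-benzyloxy-3,5-dimethoxyphenyl)-3-[4-(tert-butyldimethylsilyloxy)-3-methoxybenzyl]-4-methyldihydrofuran-2(3H)-one
Product: 16 (2S,3R)-2-[4-(tert-butyldimethylsilyloxy)-3-methoxybenzyl]-4-(4-hydroxy-3,5-dimethoxyphenyl)-3-methylbutanoic acid, via debenzylated lactone 15 (not isolated)
Conditions: H2 (3 atm), 10% Pd/C, EtOAc–AcOH (4:1), rt to 40 °C
Reagents that add atoms: none
Why: Heterogeneous catalytic hydrogenolysis, in which the aryl benzyl ether is cleaved first and the benzylic C7'–O bond of the lactone, activated by the para-hydroxyl just released, follows, so that C7' becomes a methylene and the ring opens to the acid with C8 and C8' untouched and the aryl silyl ether intact.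

Step 8
Reactants: 16 (2S,3R)-2-[4-(tert-butyldimethylsilyloxy)-3-methoxybenzyl]-4-(4-hydroxy-3,5-dimethoxyphenyl)-3-methylbutanoic acid
Product: 17 (2S,3R)-2-[4-(tert-butyldimethylsilyloxy)-3-methoxybenzyl]-4-(4-hydroxy-3,5-dimethoxyphenyl)-3-methylbutan-1-ol
Conditions: BH3·SMe2 (3 equiv), THF, 0 °C to rt; then MeOH
Reagents that add atoms: none
Why: Borane reduction of a carboxylic acid through the acyloxyborane, chemoselective beside the phenol (held as a borate until the methanol quench) and the aryl silyl ether, and without risk to the alpha stereocentre C8.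

Step 9
Reactants: 17 (2S,3R)-2-[4-(tert-butyldimethylsilyloxy)-3-methoxybenzyl]-4-(4-hydroxy-3,5-dimethoxyphenyl)-3-methylbutan-1-ol
Product: 18 4-{(2R,3S)-4-[4-(tert-butyldimethylsilyloxy)-3-methoxyphenyl]-3-(iodomethyl)-2-methylbutyl}-2,6-dimethoxyphenol
Conditions: I2 (1.3 equiv), PPh3 (1.3 equiv), imidazole (2.5 equiv), CH2Cl2, 0 °C to rt
Reagents that add atoms: iodine, II
Why: Appel-type iodination, in which the alkoxyphosphonium salt of the primary alcohol is displaced by iodide while the hindered phenol forms no lasting aryloxyphosphonium species and is returned on work-up.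

Step 10
Reactants: 18 4-{(2R,3S)-4-[4-(tert-butyldimethylsilyloxy)-3-methoxyphenyl]-3-(iodomethyl)-2-methylbutyl}-2,6-dimethoxyphenol
Product: 19 4-{(2R,3S)-4-[4-(tert-butyldimethylsilyloxy)-3-methoxyphenyl]-2,3-dimethylbutyl}-2,6-dimethoxyphenol
Conditions: Bu3SnH (1.5 equiv, 0.2 M), 2,2'-azobis(2-methylpropionitrile) (0.1 equiv), toluene, 80 °C
Reagents that add atoms: none
Why: Radical chain dehalogenation, in which the primary C9 radical takes hydrogen from the tin hydride faster than it can add to either arene at this hydride concentration, and which is neutral and does not involve a stereocentre.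

Step 11
Reactants: 19 4-{(2R,3S)-4-[4-(tert-butyldimethylsilyloxy)-3-methoxyphenyl]-2,3-dimethylbutyl}-2,6-dimethoxyphenol; 20 ethyl (S)-lactate
Product: 21 ethyl (2R)-2-(4-{(2R,3S)-4-[4-(tert-butyldimethylsilyloxy)-3-methoxyphenyl]-2,3-dimethylbutyl}-2,6-dimethoxyphenoxy)propanoate
Conditions: 20 (1.5 equiv), PPh3 (1.5 equiv), diisopropyl azodicarboxylate (1.5 equiv), THF, 0 °C to rt
Reagents that add atoms: none
Why: Mitsunobu etherification, in which the phenoxide displaces the activated lactate hydroxyl by SN2 with clean inversion, so the (S)-lactate gives the (R)-aryloxypropanoate and sets C8''.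

Step 12
Reactants: 21 ethyl (2R)-2-(4-{(2R,3S)-4-[4-(tert-butyldimethylsilyloxy)-3-methoxyphenyl]-2,3-dimethylbutyl}-2,6-dimethoxyphenoxy)propanoate
Product: 22 (2R)-2-(4-{(2R,3S)-4-[4-(tert-butyldimethylsilyloxy)-3-methoxyphenyl]-2,3-dimethylbutyl}-2,6-dimethoxyphenoxy)-N-methoxy-N-methylpropanamide
Conditions: MeNH(OMe)·HCl (3 equiv), iPrMgCl (6 equiv), THF, −20 to 0 °C; aq NH4Cl
Reagents that add atoms: N,O-dimethylhydroxylamine hydrochloride, CNOC.Cl
Why: Weinreb amide formation by direct aminolysis of the ester with the chloromagnesium amide, a cold and weakly enolising reagent that should leave C8'' intact.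

Step 13
Reactants: 23 4-bromo-2-methoxyphenol
Product: 24 (4-bromo-2-methoxyphenoxy)(tert-butyl)dimethylsilane
Conditions: t-BuMe2SiCl, imidazole, DMF, rt
Reagents that add atoms: tert-butyldimethylsilyl chloride, CC(C)(C)[Si](C)(C)Cl
Why: Standard imidazole-promoted silylation of a phenol.

Step 14
Reactants: 22 (2R)-2-(4-{(2R,3S)-4-[4-(tert-butyldimethylsilyloxy)-3-methoxyphenyl]-2,3-dimethylbutyl}-2,6-dimethoxyphenoxy)-N-methoxy-N-methylpropanamide; 24 (4-bromo-2-methoxyphenoxy)(tert-butyl)dimethylsilane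
Product: 27 (2R)-1-[4-(tert-butyldimethylsilyloxy)-3-methoxyphenyl]-2-(4-{(2R,3S)-4-[4-(tert-butyldimethylsilyloxy)-3-methoxyphenyl]-2,3-dimethylbutyl}-2,6-dimethoxyphenoxy)propan-1-one, via aryllithium 25 (not isolated), via lithium hemiaminal chelate 26 (not isolated)
Conditions: 24 (1.5 equiv), n-BuLi (1.45 equiv), THF, −78 °C; then 22, −78 to −40 °C; then AcOH, −78 °C
Reagents that add atoms: none
Why: Halogen–lithium exchange followed by Weinreb ketone synthesis, in which the five-membered lithium chelate stops the addition at the ketone level and shields the alpha-aryloxy centre from enolisation until the cold acidic quench.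

Step 15
Reactants: 27 (2R)-1-[4-(tert-butyldimethylsilyloxy)-3-methoxyphenyl]-2-(4-{(2R,3S)-4-[4-(tert-butyldimethylsilyloxy)-3-methoxyphenyl]-2,3-dimethylbutyl}-2,6-dimethoxyphenoxy)propan-1-one
Product: 28 (1S,2R)-1-[4-(tert-butyldimethylsilyloxy)-3-methoxyphenyl]-2-(4-{(2R,3S)-4-[4-(tert-butyldimethylsilyloxy)-3-methoxyphenyl]-2,3-dimethylbutyl}-2,6-dimethoxyphenoxy)propan-1-ol
Conditions: Zn(BH4)2 (ethereal stock solution), Et2O–CH2Cl2, −20 to 0 °C; aq NH4Cl
Reagents that add atoms: none
Why: Chelation-controlled hydride reduction (Cram cyclic model), in which zinc bridges the carbonyl and the aryloxy oxygen and hydride enters from the side of the C8'' hydrogen, which should give the anti (erythro) 7''S,8''R carbinol.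

Step 16
Reactants: 28 (1S,2R)-1-[4-(tert-butyldimethylsilyloxy)-3-methoxyphenyl]-2-(4-{(2R,3S)-4-[4-(tert-butyldimethylsilyloxy)-3-methoxyphenyl]-2,3-dimethylbutyl}-2,6-dimethoxyphenoxy)propan-1-ol
Product: 29 (1S,2R)-1-(4-hydroxy-3-methoxyphenyl)-2-{4-[(2R,3S)-4-(4-hydroxy-3-methoxyphenyl)-2,3-dimethylbutyl]-2,6-dimethoxyphenoxy}propan-1-ol
Conditions: Bu4NF (2.5 equiv), AcOH (2.5 equiv), THF, 0 °C
Reagents that add atoms: none
Why: Fluoride-mediated cleavage of both aryl silyl ethers, buffered with acetic acid so that the para-hydroxybenzyl alcohol meets neither free phenoxide base nor the acid that would etherify or epimerise C7''.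

**Compound list**

1 | 4-benzyloxy-3,5-dimethoxybenzaldehyde | COc1cc(C=O)cc(OC)c1OCc1ccccc1 | starting material
2 | (Z)-crotylboronic acid pinacol ester | C/C=C\CB1OC(C)(C)C(C)(C)O1 | starting material
3 | 2-{[(1R,2S)-1-(4-benzyloxy-3,5-dimethoxyphenyl)-2-methylbut-3-en-1-yl]oxy}-4,4,5,5-tetramethyl-1,3,2-dioxaborolane | CC1(C)OB(O[C@@H](c2cc(OC)c(OCc3ccccc3)c(OC)c2)[C@H](C=C)C)OC1(C)C | intermediate (not isolated)
4 | (1R,2S)-1-(4-benzyloxy-3,5-dimethoxyphenyl)-2-methylbut-3-en-1-ol | O[C@@H](c1cc(OC)c(OCc2ccccc2)c(OC)c1)[C@H](C=C)C | intermediate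
5 | (1R,2S)-1-(4-benzyloxy-3,5-dimethoxyphenyl)-4-(9-borabicyclo[3.3.1]nonan-9-yl)-2-methylbutan-1-ol (hydroxyl drawn free) | O[C@@H](c1cc(OC)c(OCc2ccccc2)c(OC)c1)[C@H](CCB1C2CCCC1CCC2)C | intermediate (not isolated)
6 | (1R,2S)-1-(4-benzyloxy-3,5-dimethoxyphenyl)-2-methylbutane-1,4-diol | O[C@@H](c1cc(OC)c(OCc2ccccc2)c(OC)c1)[C@H](CCO)C | intermediate
7 | (3S,4R)-4-(4-benzyloxy-3,5-dimethoxyphenyl)-4-hydroxy-3-methylbutanal | O[C@@H](c1cc(OC)c(OCc2ccccc2)c(OC)c1)[C@H](CC=O)C | intermediate (not isolated)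
8 | (4S,5R)-5-(4-benzyloxy-3,5-dimethoxyphenyl)-4-methyltetrahydrofuran-2-ol (both anomers) | C1C(O)O[C@@H](c2cc(OC)c(OCc3ccccc3)c(OC)c2)[C@H]1C | intermediate (not isolated)
9 | (4S,5R)-5-(4-benzyloxy-3,5-dimethoxyphenyl)-4-methyldihydrofuran-2(3H)-one (4,5-cis) | C1C(=O)O[C@@H](c2cc(OC)c(OCc3ccccc3)c(OC)c2)[C@H]1C | intermediate
10 | 4-(tert-butyldimethylsilyloxy)-3-methoxybenzaldehyde | COc1cc(C=O)ccc1O[Si](C)(C)C(C)(C)C | starting material
11 | [4-(tert-butyldimethylsilyloxy)-3-methoxyphenyl]methanol | COc1cc(CO)ccc1O[Si](C)(C)C(C)(C)C | intermediate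
12 | [4-(bromomethyl)-2-methoxyphenoxy](tert-butyl)dimethylsilane | COc1cc(CBr)ccc1O[Si](C)(C)C(C)(C)C | intermediate
13 | lithium (4S,5R)-5-(4-benzyloxy-3,5-dimethoxyphenyl)-4-methyl-4,5-dihydrofuran-2-olate | C1=C(O[Li])O[C@@H](c2cc(OC)c(OCc3ccccc3)c(OC)c2)[C@H]1C | intermediate (not isolated)
14 | (3S,4S,5R)-5-(4-benzyloxy-3,5-dimethoxyphenyl)-3-[4-(tert-butyldimethylsilyloxy)-3-methoxybenzyl]-4-methyldihydrofuran-2(3H)-one (3,4-trans, 4,5-cis) | COc1cc(C[C@@H]2C(=O)O[C@@H](c3cc(OC)c(OCc4ccccc4)c(OC)c3)[C@H]2C)ccc1O[Si](C)(C)C(C)(C)C | intermediate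
15 | (3S,4S,5R)-3-[4-(tert-butyldimethylsilyloxy)-3-methoxybenzyl]-5-(4-hydroxy-3,5-dimethoxyphenyl)-4-methyldihydrofuran-2(3H)-one | COc1cc(C[C@@H]2C(=O)O[C@@H](c3cc(OC)c(O)c(OC)c3)[C@H]2C)ccc1O[Si](C)(C)C(C)(C)C | intermediate (not isolated)
16 | (2S,3R)-2-[4-(tert-butyldimethylsilyloxy)-3-methoxybenzyl]-4-(4-hydroxy-3,5-dimethoxyphenyl)-3-methylbutanoic acid | COc1cc(C[C@H](C(=O)O)[C@H](C)Cc2cc(OC)c(O)c(OC)c2)ccc1O[Si](C)(C)C(C)(C)C | intermediate
17 | (2S,3R)-2-[4-(tert-butyldimethylsilyloxy)-3-methoxybenzyl]-4-(4-hydroxy-3,5-dimethoxyphenyl)-3-methylbutan-1-ol | COc1cc(C[C@H](CO)[C@H](C)Cc2cc(OC)c(O)c(OC)c2)ccc1O[Si](C)(C)C(C)(C)C | intermediate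
18 | 4-{(2R,3S)-4-[4-(tert-butyldimethylsilyloxy)-3-methoxyphenyl]-3-(iodomethyl)-2-methylbutyl}-2,6-dimethoxyphenol | COc1cc(C[C@H](CI)[C@H](C)Cc2cc(OC)c(O)c(OC)c2)ccc1O[Si](C)(C)C(C)(C)C | intermediate
19 | 4-{(2R,3S)-4-[4-(tert-butyldimethylsilyloxy)-3-methoxyphenyl]-2,3-dimethylbutyl}-2,6-dimethoxyphenol | COc1cc(C[C@H](C)[C@H](C)Cc2cc(OC)c(O)c(OC)c2)ccc1O[Si](C)(C)C(C)(C)C | intermediate
20 | ethyl (S)-lactate | C[C@H](O)C(=O)OCC | starting material
21 | ethyl (2R)-2-(4-{(2R,3S)-4-[4-(tert-butyldimethylsilyloxy)-3-methoxyphenyl]-2,3-dimethylbutyl}-2,6-dimethoxyphenoxy)propanoate | COc1cc(C[C@H](C)[C@H](C)Cc2cc(OC)c(O[C@H](C)C(=O)OCC)c(OC)c2)ccc1O[Si](C)(C)C(C)(C)C | intermediate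
22 | (2R)-2-(4-{(2R,3S)-4-[4-(tert-butyldimethylsilyloxy)-3-methoxyphenyl]-2,3-dimethylbutyl}-2,6-dimethoxyphenoxy)-N-methoxy-N-methylpropanamide | COc1cc(C[C@H](C)[C@H](C)Cc2cc(OC)c(O[C@H](C)C(=O)N(C)OC)c(OC)c2)ccc1O[Si](C)(C)C(C)(C)C | intermediate
23 | 4-bromo-2-methoxyphenol | COc1cc(Br)ccc1O | starting material
24 | (4-bromo-2-methoxyphenoxy)(tert-butyl)dimethylsilane | COc1cc(Br)ccc1O[Si](C)(C)C(C)(C)C | intermediate
25 | [4-(tert-butyldimethylsilyloxy)-3-methoxyphenyl]lithium | COc1cc([Li])ccc1O[Si](C)(C)C(C)(C)C | intermediate (not isolated)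
26 | tetrahedral adduct of aryllithium 25 to the carbonyl of amide 22 (lithium alkoxide, N-methoxy-N-methylamino group retained, new carbon unassigned) | COc1cc(C[C@H](C)[C@H](C)Cc2cc(OC)c(O[C@H](C)C(O[Li])(N(C)OC)c3ccc(O[Si](C)(C)C(C)(C)C)c(OC)c3)c(OC)c2)ccc1O[Si](C)(C)C(C)(C)C | intermediate (not isolated)
27 | (2R)-1-[4-(tert-butyldimethylsilyloxy)-3-methoxyphenyl]-2-(4-{(2R,3S)-4-[4-(tert-butyldimethylsilyloxy)-3-methoxyphenyl]-2,3-dimethylbutyl}-2,6-dimethoxyphenoxy)propan-1-one | COc1cc(C[C@H](C)[C@H](C)Cc2cc(OC)c(O[C@H](C)C(=O)c3ccc(O[Si](C)(C)C(C)(C)C)c(OC)c3)c(OC)c2)ccc1O[Si](C)(C)C(C)(C)C | intermediate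
28 | (1S,2R)-1-[4-(tert-butyldimethylsilyloxy)-3-methoxyphenyl]-2-(4-{(2R,3S)-4-[4-(tert-butyldimethylsilyloxy)-3-methoxyphenyl]-2,3-dimethylbutyl}-2,6-dimethoxyphenoxy)propan-1-ol | COc1cc(C[C@H](C)[C@H](C)Cc2cc(OC)c(O[C@H](C)[C@@H](O)c3ccc(O[Si](C)(C)C(C)(C)C)c(OC)c3)c(OC)c2)ccc1O[Si](C)(C)C(C)(C)C | intermediate
29 | (+)-(7''S,8S,8'R,8''R)-4,4''-dihydroxy-3,3',3'',5'-tetramethoxy-4',8''-oxy-8,8'-sesquineolignan-7''-ol, that is (1S,2R)-1-(4-hydroxy-3-methoxyphenyl)-2-{4-[(2R,3S)-4-(4-hydroxy-3-methoxyphenyl)-2,3-dimethylbutyl]-2,6-dimethoxyphenoxy}propan-1-ol | COc1cc(C[C@H](C)[C@H](C)Cc2cc(OC)c(O[C@H](C)[C@@H](O)c3ccc(O)c(OC)c3)c(OC)c2)ccc1O | target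

**Step count and risks**

Total step count: 16. Longest linear sequence: 13 steps (steps 1, 2, 3, 6 to 12, 14, 15, 16); steps 4, 5 and 13 prepare the two side fragments.

Steps most likely to fail:

1. Step 6. The para-silyloxybenzyl bromide may ionise or oligomerise before it is captured, proton transfer between product and enolate may lead to double alkylation, or the facial selectivity may be incomplete. The fallback sets out from lactone 9 and replaces the SN2 reaction by an aldol addition: enolate 13 (LiN(SiMe3)2, THF, −78 °C) is treated with the stable aldehyde 10, which should again add anti to the ring substituents and give (3R,4S,5R)-5-(4-benzyloxy-3,5-dimethoxyphenyl)-3-{[4-(tert-butyldimethylsilyloxy)-3-methoxyphenyl](hydroxy)methyl}-4-methyldihydrofuran-2(3H)-one F1 as a pair of carbinol epimers. Hydrogenolysis of this compound (H2, Pd(OH)2/C, EtOAc–AcOH) should remove the benzylic C7 hydroxyl together with the C7'–O bond and the benzyl ether, so that both epimers converge and the route is rejoined at acid 16.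

2. Step 7. Hydrogenolysis may stop after the fast loss of the O-benzyl group with the lactone C–O bond intact, or conditions forcing enough to cleave it may start to remove the aryl silyl ether. The fallback sets out from lactone 14 and cleaves the C7'–O bond by ionic hydrogenation instead (Et3SiH in large excess, CF3CO2H, CH2Cl2, 0 °C). The silane is kept concentrated so that hydride capture of the C7' cation outruns Friedel–Crafts closure onto ring A. This should give (2S,3R)-4-(4-benzyloxy-3,5-dimethoxyphenyl)-2-[4-(tert-butyldimethylsilyloxy)-3-methoxybenzyl]-3-methylbutanoic acid F2. A mild hydrogenolysis of the aryl benzyl ether alone (H2, 10% Pd/C, EtOAc, rt) then returns to the route at acid 16.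

3. Step 15. Chelation may be weak at an aryloxy oxygen flanked by two methoxy groups, which would erode the facial selectivity and admix the threo carbinol. The fallback sets out from ketone 27 and replaces substrate control by reagent control: a Corey–Bakshi–Shibata reduction with (S)-1-methyl-3,3-diphenyltetrahydro-1H,3H-pyrrolo[1,2-c][1,3,2]oxazaborole (0.2 equiv) and BH3·SMe2 in THF at −20 °C should deliver hydride to the face that gives the (S)-carbinol whatever the bias of C8''. It returns directly to carbinol 28, and no new compound arises on the way (F0).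

**Further compounds**

F1 | step 6 | (3R,4S,5R)-5-(4-benzyloxy-3,5-dimethoxyphenyl)-3-{[4-(tert-butyldimethylsilyloxy)-3-methoxyphenyl](hydroxy)methyl}-4-methyldihydrofuran-2(3H)-one (carbinol epimers) | COc1cc(C(O)[C@@H]2C(=O)O[C@@H](c3cc(OC)c(OCc4ccccc4)c(OC)c3)[C@H]2C)ccc1O[Si](C)(C)C(C)(C)C
F2 | step 7 | (2S,3R)-4-(4-benzyloxy-3,5-dimethoxyphenyl)-2-[4-(tert-butyldimethylsilyloxy)-3-methoxybenzyl]-3-methylbutanoic acid | COc1cc(C[C@H](C(=O)O)[C@H](C)Cc2cc(OC)c(OCc3ccccc3)c(OC)c2)ccc1O[Si](C)(C)C(C)(C)C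
F0 | step 15 | none | none
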